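Compare the two product rates.

| flask | left-handed substrate | right-handed substrate | partner | free catalyst | remark | time |
|---|---|---|---|---|---|---|
| violet | 14 mM | 14 mM | 2 equiv | 1.5 mol% | run made earlier |  |
| green | 14 mM | 14 mM | 2 equiv | 13 mol% | run made earlier |  |
| gamma | 14 mM | 14 mM | 2.00 equiv | 1.2 mol% |  | 2.5 d |
| beta | 14 mM | 14 mM | 2.00 equiv | 2.5 mol% |  | 2.5 d |
| eta | 14 mM | 14 mM | 2.00 equiv | 5 mol% |  | 2.5 d |
| theta | 14 mM | 14 mM | 2.00 equiv | 10 mol% |  | 2.5 d |

| run | time / h | left-handed product / % | right-handed product / % |
|---|---|---|---|
| violet | 3.00 | 1 | 0 |
| violet | 6.00 | 6 | 3 |
| violet | 10.0 | 6 | 2 |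
| violet | 15.0 | 7 | 4 |
| violet | 25.0 | 12 | 4 |
| violet | 40.0 | 18 | 3 |
| green | 8.00 | 26 | 11 |
| green | 15.0 | 32 | 15 |
| green | 20.0 | 40 | 17 |
| green | 30.0 | 42 | 23 |
| green | 40.0 | 40 | 23 |

(scatter of a reading: 2 percentage points)

- free catalyst is single-handed; left-handed substrate and right-handed substrate are mirror images of each other, charged as a racemate, each of them at the stated concentration
- an excess is the difference of the two amounts in percent of their sum
- "hardly changes" means that all values lie within two and a half points (for a concentration: within two and a half percent of the largest)

- excess of left-handed product over right-handed product at the end for gamma, beta, eta, theta, in this order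
- the shape of the row from first to last (falls, then rises / rises all the way / falls all the way / hardly changes / rises, then falls)

Let L and R be the left-handed and right-handed substrate still in the flask. If each product forms in proportion to its own substrate, the momentary ratio of left-handed to right-handed product rate is m = s·L/R, where s is the selectivity factor. Each substrate is half of the pooled charge, so the logarithms of the fractions left stand in the ratio s. The green run reads 2.95 at 8.00 h for this selectivity factor, and 2.86 at 15.0 h. At the start L equals R, so m equals s and the excess is (s − 1)/(s + 1), or 49.4% on the first reading.

Time comes first. By hand, with s above one, the left-handed substrate falls faster, so m drifts down and later product carries less excess. The green run does this, going from 40.5% at 8.00 h to 27.0% at 40.0 h.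

Loading comes next. By hand, a catalyst multiplying both rates cancels from m, so more of it carries a flask further down the same drift in a given time. The runs point that way: the violet run at 1.5 mol% reads 50.0% at 25.0 h, and the green run at 13 mol% reads 29.2% at 30.0 h, though the violet figure is rough, with 4% of right-handed product against a scatter of 2 percentage points.

This reckoning therefore commits to a row that starts under 49.4% and falls with loading, without point values. The forecast gives 48%, 42%, 33% and 24%, so its row falls all the way, and its ground is “The excess therefore falls steadily with loading.”

The flasks give 46.3%, 42.2%, 37.1% and 31.3%, so the row falls all the way, with gamma under 49.4%.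

    partner + free catalyst + left-handed substrate → free catalyst + left-handed product (k = 2400 M⁻² h⁻¹)
    partner + free catalyst + right-handed substrate → free catalyst + right-handed product (k = 760 M⁻² h⁻¹)
    left-handed substrate ⇌ right-handed substrate (k = 0.00470 h⁻¹)
    2 free catalyst → spent catalyst (k = 3.40 M⁻¹ h⁻¹)

Theta ends 7.3 points above the forecast, with 63.6% of its catalyst free and 36.4% spent. Put to the end amounts, the s read from the first green reading, with the scatter of that reading, reckons m at about 2.23 in gamma and about 1.07 in theta. From 1.25 d to 2.50 d gamma gains 8.3 points of left-handed and 3.3 points of right-handed product, and theta gains 6.6 points and 5.5 points.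

(The data are calculated from invented constants.)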